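**Assumption:** the target SMILES has no stereocentre and no stereodescriptor, so the compound is achiral and is made as such; stereocentres that appear in intermediates are racemic and vanish on aromatisation.

## Retrosynthetic overview

1. The furan is the only ring formed, and it is closed last: acid cyclodehydration of a phenol onto an aryl ketone (O1–C2), together with loss of all four MOM groups. Both benzene rings are bought.
2. The ketone comes from an α-aryl-α-methyl allyl β-keto ester (Pd-mediated deallylation, loss of CO2), itself made by oxidising a β-hydroxy ester.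
3. Key C–C bond (future C2–C3): intermolecular aldol addition of the lithium enolate of a ring A allyl 2-arylpropanoate to a fully substituted ring B benzaldehyde.
4. Ring B aldehyde from 2,4,6-trihydroxybenzaldehyde: bis-MOM, O-allylation, ortho-Claisen, O-methylation, allyl-to-prenyl cross-metathesis.
5. Ring A ester from (2,4-dimethoxyphenyl)acetic acid: demethylation, allyl ester, MOM protection, α-methylation.

## Ring A fragment

Step 1
Reactants: 1 (2,4-dimethoxyphenyl)acetic acid
Product: 2 (2,4-dihydroxyphenyl)acetic acid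
Conditions: BBr3 (3.5 equiv), CH2Cl2, −78 °C → rt; then H2O, 0 °C
Reagents that add atoms: none
Why: Lewis-acid ether cleavage (BBr3 demethylation) removes both aryl methyl ethers so that the ring A oxygens can later carry acid-labile groups distinguishable from the ring B methyl ether.

Step 2
Reactants: 2 (2,4-dihydroxyphenyl)acetic acid
Product: 3 allyl 2-(2,4-dihydroxyphenyl)acetate
Conditions: allyl bromide (1.1 equiv), KHCO3 (1.2 equiv), DMF, rt
Reagents that add atoms: allyl bromide (3-bromoprop-1-ene), C=CCBr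
Why: Chemoselective carboxylate O-alkylation (SN2): bicarbonate deprotonates only the carboxylic acid, so the phenols stay free and no acid-driven ring closure onto the ortho phenol can compete.

Step 3
Reactants: 3 allyl 2-(2,4-dihydroxyphenyl)acetate
Product: 4 allyl 2-[2,4-bis(methoxymethoxy)phenyl]acetate
Conditions: MOMCl (2.6 equiv), iPr2NEt (3 equiv), CH2Cl2, 0 °C → rt
Reagents that add atoms: chloromethyl methyl ether (MOMCl), COCCl
Why: Standard phenol acetalisation (Williamson-type alkylation) gives base-stable MOM ethers that survive the enolate chemistry and fall off in the final acid step.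

Step 4
Reactants: 4 allyl 2-[2,4-bis(methoxymethoxy)phenyl]acetate
Product: 6 allyl 2-[2,4-bis(methoxymethoxy)phenyl]propanoate (racemic), via lithium ester enolate 5 (not isolated)
Conditions: LiN(iPr)2 (1.05 equiv), THF, −78 °C; then MeI (1.2 equiv), −78 → −30 °C
Reagents that add atoms: iodomethane, CI
Why: Enolate C-alkylation of an arylacetate with one equivalent of base gives clean mono-methylation and installs the carbon that becomes the 3-methyl group; the new stereocentre is racemic and is later erased.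

## Ring B fragment

Step 5
Reactants: 7 phloroglucinaldehyde (2,4,6-trihydroxybenzaldehyde)
Product: 8 2-hydroxy-4,6-bis(methoxymethoxy)benzaldehyde
Conditions: MOMCl (2.2 equiv), iPr2NEt (2.5 equiv), CH2Cl2, 0 °C → rt
Reagents that add atoms: chloromethyl methyl ether (MOMCl), COCCl
Why: Selective phenol alkylation: after the 4-OH and one ortho OH are protected, the last OH is strongly hydrogen-bonded to the aldehyde and does not react under amine-base conditions.

Step 6
Reactants: 8 2-hydroxy-4,6-bis(methoxymethoxy)benzaldehyde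
Product: 9 2-(allyloxy)-4,6-bis(methoxymethoxy)benzaldehyde
Conditions: allyl bromide (1.5 equiv), K2CO3 (2 equiv), DMF, 50 °C
Reagents that add atoms: allyl bromide (3-bromoprop-1-ene), C=CCBr
Why: Williamson ether synthesis with a reactive primary allylic bromide alkylates even the chelated phenol under carbonate in DMF.

Step 7
Reactants: 9 2-(allyloxy)-4,6-bis(methoxymethoxy)benzaldehyde
Product: 11 3-allyl-2-hydroxy-4,6-bis(methoxymethoxy)benzaldehyde, via ortho-dienone 10 (not isolated)
Conditions: PhNEt2, 190 °C, Ar (sealed tube)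
Reagents that add atoms: none
Why: Aromatic Claisen rearrangement ([3,3]-sigmatropic) delivers the allyl group to C3, the only free ortho position (C1 carries the formyl group), which fixes the carbon chain between the future OMe and the 4-oxygen without ambiguity.

Step 8
Reactants: 11 3-allyl-2-hydroxy-4,6-bis(methoxymethoxy)benzaldehyde
Product: 12 3-allyl-2-methoxy-4,6-bis(methoxymethoxy)benzaldehyde
Conditions: MeI (3 equiv), K2CO3 (2 equiv), DMF, 40 °C
Reagents that add atoms: iodomethane, CI
Why: Williamson O-methylation of the liberated phenol places the single methyl ether of the target exactly between the formyl carbon and the allyl carbon.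

Step 9
Reactants: 12 3-allyl-2-methoxy-4,6-bis(methoxymethoxy)benzaldehyde
Product: 13 2-methoxy-4,6-bis(methoxymethoxy)-3-(3-methylbut-2-en-1-yl)benzaldehyde
Conditions: 2-methylbut-2-ene (excess, co-solvent), second-generation Grubbs catalyst RuCl2(=CHPh)(PCy3)(H2IMes) (3 mol%), CH2Cl2, 40 °C
Reagents that add atoms: 2-methylbut-2-ene, CC=C(C)C
Why: Olefin cross-metathesis of a terminal allyl arene with excess 2-methylbut-2-ene converts allyl to prenyl with loss of propene; the aldehyde and acetals are inert to the ruthenium carbene.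

## Fragment union and endgame

Step 10
Reactants: 6 allyl 2-[2,4-bis(methoxymethoxy)phenyl]propanoate; 13 2-methoxy-4,6-bis(methoxymethoxy)-3-(3-methylbut-2-en-1-yl)benzaldehyde
Product: 15 allyl 2-[2,4-bis(methoxymethoxy)phenyl]-3-hydroxy-3-[2-methoxy-4,6-bis(methoxymethoxy)-3-(3-methylbut-2-en-1-yl)phenyl]-2-methylpropanoate (racemic diastereomer mixture), via lithium propanoate enolate 14 (not isolated)
Conditions: 6 (1.3 equiv), LiN(iPr)2 (1.35 equiv), THF, −78 °C, 45 min; then 13, −78 °C, 2 h; AcOH quench at −78 °C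
Reagents that add atoms: none
Why: Crossed aldol addition of a preformed lithium ester enolate to a non-enolisable aldehyde forges the bond that becomes C2–C3 of the benzofuran; the two new stereocentres form without control and both are erased in steps 11 to 13, and the cold quench prevents retro-aldol.

Step 11
Reactants: 15 the aldol adduct
Product: 16 allyl 2-[2,4-bis(methoxymethoxy)phenyl]-3-[2-methoxy-4,6-bis(methoxymethoxy)-3-(3-methylbut-2-en-1-yl)phenyl]-2-methyl-3-oxopropanoate (racemic)
Conditions: Dess–Martin periodinane (1.5 equiv), CH2Cl2, 0 °C → rt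
Reagents that add atoms: none
Why: Dess–Martin oxidation handles hindered benzylic alcohols under non-basic conditions, so no retro-aldol occurs, and it leaves the prenyl alkene, allyl ester and MOM ethers alone.

Step 12
Reactants: 16 the allyl β-keto ester
Product: 18 2-[2,4-bis(methoxymethoxy)phenyl]-1-[2-methoxy-4,6-bis(methoxymethoxy)-3-(3-methylbut-2-en-1-yl)phenyl]propan-1-one (racemic), via β-keto acid 17 (not isolated)
Conditions: Pd(PPh3)4 (5 mol%), morpholine (5 equiv), THF, rt → 40 °C
Reagents that add atoms: none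
Why: Tsuji–Trost deallylation: zerovalent palladium ionises the allyl ester, excess morpholine traps the π-allyl fragment (suppressing C-allylation), and the quaternary β-keto acid loses CO2 at near-neutral pH, avoiding hydroxide and retro-Claisen cleavage.

Step 13
Reactants: 18 the tetra-MOM ketone
Product: 21 glycybenzofuran, via tetraphenol ketone 19 (not isolated), via cyclic hemiketal 20 (not isolated)
Conditions: HCl (1.25 M in MeOH), 45 °C, Ar
Reagents that add atoms: none
Why: Acid-catalysed acetal exchange frees the four phenols, and the ring A ortho phenol then adds to the ketone and dehydrates (cyclodehydration to the aromatic benzofuran); the aryl methyl ether is stable, and mild acid at moderate temperature keeps the prenyl group from cyclising onto its neighbouring phenol.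

## Compound list

1 | (2,4-dimethoxyphenyl)acetic acid | COc1ccc(CC(=O)O)c(OC)c1 | starting material
2 | (2,4-dihydroxyphenyl)acetic acid | OC(=O)Cc1ccc(O)cc1O | intermediate
3 | allyl 2-(2,4-dihydroxyphenyl)acetate | C=CCOC(=O)Cc1ccc(O)cc1O | intermediate
4 | allyl 2-[2,4-bis(methoxymethoxy)phenyl]acetate | C=CCOC(=O)Cc1ccc(OCOC)cc1OCOC | intermediate
5 | lithium enolate of 4 (not isolated) | C=CCOC([O-])=Cc1ccc(OCOC)cc1OCOC.[Li+] | intermediate
6 | allyl 2-[2,4-bis(methoxymethoxy)phenyl]propanoate (racemic) | C=CCOC(=O)C(C)c1ccc(OCOC)cc1OCOC | intermediate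
7 | 2,4,6-trihydroxybenzaldehyde (phloroglucinaldehyde) | O=Cc1c(O)cc(O)cc1O | starting material
8 | 2-hydroxy-4,6-bis(methoxymethoxy)benzaldehyde | O=Cc1c(O)cc(OCOC)cc1OCOC | intermediate
9 | 2-(allyloxy)-4,6-bis(methoxymethoxy)benzaldehyde | O=Cc1c(OCC=C)cc(OCOC)cc1OCOC | intermediate
10 | 6-allyl-2-formyl-3,5-bis(methoxymethoxy)cyclohexa-2,4-dien-1-one (racemic ortho-dienone, not isolated) | O=CC1=C(OCOC)C=C(OCOC)C(CC=C)C1=O | intermediate
11 | 3-allyl-2-hydroxy-4,6-bis(methoxymethoxy)benzaldehyde | O=Cc1c(O)c(CC=C)c(OCOC)cc1OCOC | intermediate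
12 | 3-allyl-2-methoxy-4,6-bis(methoxymethoxy)benzaldehyde | O=Cc1c(OC)c(CC=C)c(OCOC)cc1OCOC | intermediate
13 | 2-methoxy-4,6-bis(methoxymethoxy)-3-(3-methylbut-2-en-1-yl)benzaldehyde | O=Cc1c(OC)c(CC=C(C)C)c(OCOC)cc1OCOC | intermediate
14 | lithium enolate of 6 (not isolated) | C=CCOC([O-])=C(C)c1ccc(OCOC)cc1OCOC.[Li+] | intermediate
15 | allyl 2-[2,4-bis(methoxymethoxy)phenyl]-3-hydroxy-3-[2-methoxy-4,6-bis(methoxymethoxy)-3-(3-methylbut-2-en-1-yl)phenyl]-2-methylpropanoate (racemic diastereomer mixture) | C=CCOC(=O)C(C)(c1ccc(OCOC)cc1OCOC)C(O)c1c(OC)c(CC=C(C)C)c(OCOC)cc1OCOC | intermediate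
16 | allyl 2-[2,4-bis(methoxymethoxy)phenyl]-3-[2-methoxy-4,6-bis(methoxymethoxy)-3-(3-methylbut-2-en-1-yl)phenyl]-2-methyl-3-oxopropanoate (racemic) | C=CCOC(=O)C(C)(c1ccc(OCOC)cc1OCOC)C(=O)c1c(OC)c(CC=C(C)C)c(OCOC)cc1OCOC | intermediate
17 | 2-[2,4-bis(methoxymethoxy)phenyl]-3-[2-methoxy-4,6-bis(methoxymethoxy)-3-(3-methylbut-2-en-1-yl)phenyl]-2-methyl-3-oxopropanoic acid (racemic, not isolated) | OC(=O)C(C)(c1ccc(OCOC)cc1OCOC)C(=O)c1c(OC)c(CC=C(C)C)c(OCOC)cc1OCOC | intermediate
18 | 2-[2,4-bis(methoxymethoxy)phenyl]-1-[2-methoxy-4,6-bis(methoxymethoxy)-3-(3-methylbut-2-en-1-yl)phenyl]propan-1-one (racemic) | CC(c1ccc(OCOC)cc1OCOC)C(=O)c1c(OC)c(CC=C(C)C)c(OCOC)cc1OCOC | intermediate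
19 | 2-(2,4-dihydroxyphenyl)-1-[4,6-dihydroxy-2-methoxy-3-(3-methylbut-2-en-1-yl)phenyl]propan-1-one (racemic, not isolated) | CC(c1ccc(O)cc1O)C(=O)c1c(OC)c(CC=C(C)C)c(O)cc1O | intermediate
20 | 2-[4,6-dihydroxy-2-methoxy-3-(3-methylbut-2-en-1-yl)phenyl]-3-methyl-2,3-dihydrobenzofuran-2,6-diol (racemic diastereomer mixture, not isolated) | CC1c2ccc(O)cc2OC1(O)c1c(OC)c(CC=C(C)C)c(O)cc1O | intermediate
21 | glycybenzofuran, 2-[4,6-dihydroxy-2-methoxy-3-(3-methylbut-2-en-1-yl)phenyl]-3-methylbenzofuran-6-ol (achiral) | COc1c(CC=C(C)C)c(O)cc(O)c1-c1oc2cc(O)ccc2c1C | target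

## Step count and risk

Total steps: 13. Longest linear sequence: 9 steps (7 → 21, steps 5 to 13). The ring A branch is 8 steps (1 → 21, steps 1 to 4 and 10 to 13).

**Step 10 (aldol).** A tetrasubstituted enolate must add to a 2,6-disubstituted, electron-rich benzaldehyde, and the congested aldolate can revert on warming. Fallback: set out from the unmethylated ester 4 and aldehyde 13 and add the methyl group after the C–C bond is made. LiN(iPr)2 (THF, −78 °C) converts 4 into enolate 5, whose aldol addition to 13 gives the less hindered secondary aldol allyl 2-[2,4-bis(methoxymethoxy)phenyl]-3-hydroxy-3-[2-methoxy-4,6-bis(methoxymethoxy)-3-(3-methylbut-2-en-1-yl)phenyl]propanoate F1. Dess–Martin oxidation gives the enolisable β-keto ester allyl 2-[2,4-bis(methoxymethoxy)phenyl]-3-[2-methoxy-4,6-bis(methoxymethoxy)-3-(3-methylbut-2-en-1-yl)phenyl]-3-oxopropanoate F2. C-methylation of its doubly stabilised enolate (K2CO3, MeI, acetone, rt) comes back to the route at 16.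

**Step 13 (global acid step).** The prenyl group sits next to a phenol that is freed in acid, so chroman formation can compete, as can capture of the MOM-derived cation by the phloroglucinol ring. Fallback: install the prenyl group last so that it never meets acid. Set out from the allyl aldehyde 12, leaving out step 9. Aldol addition of enolate 14 (from 6) gives allyl 3-[3-allyl-2-methoxy-4,6-bis(methoxymethoxy)phenyl]-2-[2,4-bis(methoxymethoxy)phenyl]-3-hydroxy-2-methylpropanoate F3. Dess–Martin oxidation gives allyl 3-[3-allyl-2-methoxy-4,6-bis(methoxymethoxy)phenyl]-2-[2,4-bis(methoxymethoxy)phenyl]-2-methyl-3-oxopropanoate F4. Pd(PPh3)4 and morpholine cleave only the allyl ester, giving 3-[3-allyl-2-methoxy-4,6-bis(methoxymethoxy)phenyl]-2-[2,4-bis(methoxymethoxy)phenyl]-2-methyl-3-oxopropanoic acid F5 (not isolated), which loses CO2 to 1-[3-allyl-2-methoxy-4,6-bis(methoxymethoxy)phenyl]-2-[2,4-bis(methoxymethoxy)phenyl]propan-1-one F6. Methanolic HCl then leads through 1-(3-allyl-4,6-dihydroxy-2-methoxyphenyl)-2-(2,4-dihydroxyphenyl)propan-1-one F7 and the hemiketal 2-(3-allyl-4,6-dihydroxy-2-methoxyphenyl)-3-methyl-2,3-dihydrobenzofuran-2,6-diol F8 (neither isolated) to 2-(3-allyl-4,6-dihydroxy-2-methoxyphenyl)-3-methylbenzofuran-6-ol F9. Cross-metathesis of F9 with 2-methylbut-2-ene (second-generation Grubbs catalyst RuCl2(=CHPh)(PCy3)(H2IMes), CH2Cl2, 40 °C) comes back to the route at the target 21.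

**Step 7 (Claisen rearrangement).** The reaction needs about 190 °C in the presence of an aldehyde and two acetals, and some allyl may travel on to the para position (C5) by a further Cope shift. Fallback: replace the sigmatropic step by halogenation and cross-coupling. Set out from 8. Iodination directed ortho to the free phenol (BnMe3N·ICl2, CaCO3, CH2Cl2–MeOH, rt) gives 2-hydroxy-3-iodo-4,6-bis(methoxymethoxy)benzaldehyde F10. O-methylation (MeI, K2CO3, DMF) gives 3-iodo-2-methoxy-4,6-bis(methoxymethoxy)benzaldehyde F11. Stille coupling with allyltributylstannane (Pd(PPh3)4, DMF, 90 °C) comes back to the route at 12.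

## Further compounds

F1 | step 10 | allyl 2-[2,4-bis(methoxymethoxy)phenyl]-3-hydroxy-3-[2-methoxy-4,6-bis(methoxymethoxy)-3-(3-methylbut-2-en-1-yl)phenyl]propanoate (racemic diastereomer mixture) | C=CCOC(=O)C(c1ccc(OCOC)cc1OCOC)C(O)c1c(OC)c(CC=C(C)C)c(OCOC)cc1OCOC
F2 | step 10 | allyl 2-[2,4-bis(methoxymethoxy)phenyl]-3-[2-methoxy-4,6-bis(methoxymethoxy)-3-(3-methylbut-2-en-1-yl)phenyl]-3-oxopropanoate (racemic) | C=CCOC(=O)C(c1ccc(OCOC)cc1OCOC)C(=O)c1c(OC)c(CC=C(C)C)c(OCOC)cc1OCOC
F3 | step 13 | allyl 3-[3-allyl-2-methoxy-4,6-bis(methoxymethoxy)phenyl]-2-[2,4-bis(methoxymethoxy)phenyl]-3-hydroxy-2-methylpropanoate (racemic diastereomer mixture) | C=CCOC(=O)C(C)(c1ccc(OCOC)cc1OCOC)C(O)c1c(OC)c(CC=C)c(OCOC)cc1OCOC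
F4 | step 13 | allyl 3-[3-allyl-2-methoxy-4,6-bis(methoxymethoxy)phenyl]-2-[2,4-bis(methoxymethoxy)phenyl]-2-methyl-3-oxopropanoate (racemic) | C=CCOC(=O)C(C)(c1ccc(OCOC)cc1OCOC)C(=O)c1c(OC)c(CC=C)c(OCOC)cc1OCOC
F5 | step 13 | 3-[3-allyl-2-methoxy-4,6-bis(methoxymethoxy)phenyl]-2-[2,4-bis(methoxymethoxy)phenyl]-2-methyl-3-oxopropanoic acid (racemic, not isolated) | OC(=O)C(C)(c1ccc(OCOC)cc1OCOC)C(=O)c1c(OC)c(CC=C)c(OCOC)cc1OCOC
F6 | step 13 | 1-[3-allyl-2-methoxy-4,6-bis(methoxymethoxy)phenyl]-2-[2,4-bis(methoxymethoxy)phenyl]propan-1-one (racemic) | CC(c1ccc(OCOC)cc1OCOC)C(=O)c1c(OC)c(CC=C)c(OCOC)cc1OCOC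
F7 | step 13 | 1-(3-allyl-4,6-dihydroxy-2-methoxyphenyl)-2-(2,4-dihydroxyphenyl)propan-1-one (racemic, not isolated) | CC(c1ccc(O)cc1O)C(=O)c1c(OC)c(CC=C)c(O)cc1O
F8 | step 13 | 2-(3-allyl-4,6-dihydroxy-2-methoxyphenyl)-3-methyl-2,3-dihydrobenzofuran-2,6-diol (racemic diastereomer mixture, not isolated) | CC1c2ccc(O)cc2OC1(O)c1c(OC)c(CC=C)c(O)cc1O
F9 | step 13 | 2-(3-allyl-4,6-dihydroxy-2-methoxyphenyl)-3-methylbenzofuran-6-ol | COc1c(CC=C)c(O)cc(O)c1-c1oc2cc(O)ccc2c1C
F10 | step 7 | 2-hydroxy-3-iodo-4,6-bis(methoxymethoxy)benzaldehyde | O=Cc1c(O)c(I)c(OCOC)cc1OCOC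
F11 | step 7 | 3-iodo-2-methoxy-4,6-bis(methoxymethoxy)benzaldehyde | O=Cc1c(OC)c(I)c(OCOC)cc1OCOC
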